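**Plan**
1. Retrosynthesis: remove the two silyl ethers and a helper hydroxyl on C2, then cut ring C at O1–C2 and at C3–C4 in a single operation.
2. Enabling feature: O1 and C4 sit on the adjacent ring A carbons C8a and C4a, so ring A plus C4 is a latent ortho-quinone methide (1-oxadiene O1=C8a–C4a=C4H2). C2–C3 with ring B on C3 is the enamine of an arylacetaldehyde (C2 at the aldehyde level), and ring C is their [4+2] adduct.
3. Forward: both halves come from 2,4-dihydroxybenzaldehyde. C3-prenylation, silylation, reduction and sulfinate exchange give the ring A quinone methide precursor; chromenylation with prenal, silylation and one-carbon homologation give the ring B arylacetaldehyde.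
4. Ring order: the pyran ring fused to ring B (step 5), then ring C (step 9), then deoxygenation at C2 and desilylation.
5. Stereochemistry: the only stereocentre, C3, is set in the ring C-forming step by an (S)-prolinol silyl ether catalyst that shields one face of the enamine; it is not touched afterwards.

Key step: step 9

Remark: isoflavan numbering is used (ring C: O1, C2, C3, C4; ring A: C4a to C8a; ring B: primed locants). The stereocentre C3 of the target is S. The C2 hydroxyl carried from step 9 to step 10 is a helper, so its configuration is immaterial.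

**Route**

Step 1
Reactants: 1 2,4-dihydroxybenzaldehyde; 2 1-bromo-3-methylbut-2-ene (prenyl bromide)
Product: 3 2,4-dihydroxy-3-(3-methylbut-2-en-1-yl)benzaldehyde
Conditions: KOH (10 % aq), 0 °C → rt; O-prenyl and C5 isomers removed by chromatography, unreacted 1 recycled
Reagents that add atoms: none
Why: C-alkylation of the resorcinol dianion in water (nuclear prenylation), where hydration of the phenoxide oxygens favours attack through carbon and C3, flanked by both oxygens, is the most nucleophilic ring position.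

Step 2
Reactants: 3 2,4-dihydroxy-3-(3-methylbut-2-en-1-yl)benzaldehyde
Product: 4 2-hydroxy-3-(3-methylbut-2-en-1-yl)-4-[(triisopropylsilyl)oxy]benzaldehyde
Conditions: TIPSCl (1.05 equiv), imidazole, DMF, 0 °C
Reagents that add atoms: triisopropylsilyl chloride, CC(C)[Si](Cl)(C(C)C)C(C)C
Why: selective O-silylation, since the C2 hydroxyl is held in a hydrogen bond to the formyl group and only the C4 hydroxyl (the later C7 oxygen) reacts; this blocks any para-quinone methide later.

Step 3
Reactants: 4 2-hydroxy-3-(3-methylbut-2-en-1-yl)-4-[(triisopropylsilyl)oxy]benzaldehyde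
Product: 5 6-(hydroxymethyl)-2-(3-methylbut-2-en-1-yl)-3-[(triisopropylsilyl)oxy]phenol
Conditions: NaBH4, THF/MeOH, 0 °C
Reagents that add atoms: none
Why: borohydride reduction of the aldehyde to the salicyl alcohol; the aryl silyl ether and the prenyl group are inert.

Step 4
Reactants: 5 6-(hydroxymethyl)-2-(3-methylbut-2-en-1-yl)-3-[(triisopropylsilyl)oxy]phenol
Product: 6 2-(3-methylbut-2-en-1-yl)-6-{[(4-methylphenyl)sulfonyl]methyl}-3-[(triisopropylsilyl)oxy]phenol
Conditions: p-TolSO2H (1.5 equiv), CH2Cl2, rt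
Reagents that add atoms: p-toluenesulfinic acid, Cc1ccc(cc1)S(=O)O
Why: acid-promoted ionisation of the salicyl alcohol to the oxygen-stabilised benzylic cation and capture at sulfur by the sulfinate (SN1 sulfone formation, water the only by-product) gives a bench-stable precursor that releases the quinone methide only on deprotonation.

Step 5
Reactants: 1 2,4-dihydroxybenzaldehyde; 7 3-methylbut-2-enal
Product: 9 5-hydroxy-2,2-dimethyl-2H-chromene-6-carbaldehyde, via dienone 8 (not isolated)
Conditions: ethylenediammonium diacetate (10 mol %), xylene, reflux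
Reagents that add atoms: none
Why: Knoevenagel-type condensation of the enal at C3 of the resorcinol gives the 1-oxatriene 8, which closes by oxa-6π electrocyclisation; the chelated C2 hydroxyl stays free and the C4 oxygen becomes the pyran oxygen, which is the angular chromene that ring B needs.

Step 6
Reactants: 9 5-hydroxy-2,2-dimethyl-2H-chromene-6-carbaldehyde
Product: 10 5-[(tert-butyldimethylsilyl)oxy]-2,2-dimethyl-2H-chromene-6-carbaldehyde
Conditions: TBSCl, imidazole, DMAP (cat.), DMF, rt
Reagents that add atoms: tert-butyldimethylsilyl chloride, CC(C)(C)[Si](C)(C)Cl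
Why: silylation of the remaining phenol, so that the later arylacetaldehyde cannot close to a benzofuranol lactol.

Step 7
Reactants: 10 5-[(tert-butyldimethylsilyl)oxy]-2,2-dimethyl-2H-chromene-6-carbaldehyde
Product: 11 tert-butyl{[6-(2-methoxyethenyl)-2,2-dimethyl-2H-chromen-5-yl]oxy}dimethylsilane (E/Z mixture)
Conditions: MeOCH2PPh3Cl, KOtBu, THF, 0 °C → rt
Reagents that add atoms: (methoxymethyl)triphenylphosphonium chloride, COC[P+](c1ccccc1)(c1ccccc1)c1ccccc1.[Cl-]
Why: Wittig methoxymethylenation adds the carbon that becomes C2; the alkene geometry is irrelevant because both isomers hydrolyse to the same aldehyde.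

Step 8
Reactants: 11 tert-butyl{[6-(2-methoxyethenyl)-2,2-dimethyl-2H-chromen-5-yl]oxy}dimethylsilane
Product: 12 {5-[(tert-butyldimethylsilyl)oxy]-2,2-dimethyl-2H-chromen-6-yl}acetaldehyde
Conditions: HCl (2 M aq), THF, rt; crude aldehyde used at once
Reagents that add atoms: water, O
Why: acid-catalysed enol ether hydrolysis (protonation at the aryl-bearing carbon, hydration, loss of methanol); the aryl silyl ether and the chromene should tolerate dilute aqueous acid at room temperature.

Step 9
Reactants: 6 2-(3-methylbut-2-en-1-yl)-6-{[(4-methylphenyl)sulfonyl]methyl}-3-[(triisopropylsilyl)oxy]phenol; 12 {5-[(tert-butyldimethylsilyl)oxy]-2,2-dimethyl-2H-chromen-6-yl}acetaldehyde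
Product: 16 (3S)-3-{5-[(tert-butyldimethylsilyl)oxy]-2,2-dimethyl-2H-chromen-6-yl}-8-(3-methylbut-2-en-1-yl)-7-[(triisopropylsilyl)oxy]chroman-2-ol (lactol; both C2 epimers), via ortho-quinone methide 13 (not isolated), via E-enamine 14 (not isolated), via cyclic N,O-aminal 15 (not isolated)
Conditions: (S)-2-[diphenyl(trimethylsilyloxy)methyl]pyrrolidine (20 mol %), powdered K2CO3 (1.5 equiv), CH2Cl2, 0 °C; 6 added slowly to 12 (1.5 equiv); short silica plug, crude lactol taken on
Reagents that add atoms: none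
Why: K2CO3 deprotonates the phenol of 6 and the phenoxide expels p-toluenesulfinate to give ortho-quinone methide 13 (1-oxadiene O1=C8a–C4a=C4H2) while the amine condenses with 12 to E-enamine 14; the aryl-bearing enamine carbon adds to the exocyclic methylene (C3–C4) and the quinone methide oxygen closes on the enamine α-carbon (O1–C2) in an inverse-electron-demand oxa-Diels–Alder reaction (or its Michael/hemiaminalisation equivalent) to give aminal 15, which the water of condensation hydrolyses to 16 with release of the catalyst. The closest known reaction type is the secondary-amine-catalysed enantioselective [4+2] annulation of aldehydes with ortho-quinone methides generated in situ from 2-(sulfonylmethyl)phenols. Ring C closes by [4+2] cycloaddition, which in the stepwise reading is a 6-exo-trig attack of the phenoxide on the iminium carbon. The new stereocentre C3 is controlled by the catalyst: the diphenyl(silyloxy)methyl group shields one face of the anti E-enamine so that C4 adds to the open face, which with the (S)-catalyst gives 3S (the same facial sense as in its Michael additions), while C2 forms as an epimer mixture that step 10 erases. The step needs isoflavan and not flavan regiochemistry, secured by the polarity of the partners (only the ring B-bearing enamine carbon is nucleophilic, only C4 is electrophilic), and it needs an ortho- and not a para-quinone methide and an open-chain aldehyde, both secured by the silyl ethers on the C7 and C2' oxygens. Slow addition of 6 keeps 13 dilute against self-dimerisation, and the α-branched lactol re-forms an enamine with the hindered catalyst only slowly, which protects the C3 configuration.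

Step 10
Reactants: 16 (3S)-3-{5-[(tert-butyldimethylsilyl)oxy]-2,2-dimethyl-2H-chromen-6-yl}-8-(3-methylbut-2-en-1-yl)-7-[(triisopropylsilyl)oxy]chroman-2-ol
Product: 17 tert-butyl({6-[(3S)-8-(3-methylbut-2-en-1-yl)-7-[(triisopropylsilyl)oxy]chroman-3-yl]-2,2-dimethyl-2H-chromen-5-yl}oxy)dimethylsilane
Conditions: Et3SiH (3 equiv), BF3·OEt2 (1.5 equiv), CH2Cl2, −78 → −30 °C
Reagents that add atoms: none
Why: BF3-promoted ionisation of the lactol to the cyclic oxocarbenium ion and hydride capture from the silane (ionic reduction of a lactol) turns the helper C2–OH into CH2 without breaking O1–C2 or touching C3; both phenols are silylated so they cannot add to the prenyl or chromene alkenes, and the low temperature suppresses alkene protonation.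

Step 11
Reactants: 17 tert-butyl({6-[(3S)-8-(3-methylbut-2-en-1-yl)-7-[(triisopropylsilyl)oxy]chroman-3-yl]-2,2-dimethyl-2H-chromen-5-yl}oxy)dimethylsilane
Product: 18 (3S)-3-(5-hydroxy-2,2-dimethyl-2H-chromen-6-yl)-8-(3-methylbut-2-en-1-yl)chroman-7-ol (CNP0263294.1)
Conditions: Bu4NF (2.5 equiv), AcOH (2.5 equiv), THF, 0 °C, under argon
Reagents that add atoms: none
Why: fluoride-mediated cleavage of both aryl silyl ethers, buffered with acetic acid so that the electron-rich phenoxides are protonated at once; the prenyl group, the chromene and C3 are unaffected.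

**Compound list**
1 | 2,4-dihydroxybenzaldehyde | O=Cc1ccc(O)cc1O | starting material
2 | 1-bromo-3-methylbut-2-ene (prenyl bromide) | CC(C)=CCBr | starting material
3 | 2,4-dihydroxy-3-(3-methylbut-2-en-1-yl)benzaldehyde | CC(C)=CCc1c(O)ccc(C=O)c1O | intermediate
4 | 2-hydroxy-3-(3-methylbut-2-en-1-yl)-4-[(triisopropylsilyl)oxy]benzaldehyde | CC(C)=CCc1c(O[Si](C(C)C)(C(C)C)C(C)C)ccc(C=O)c1O | intermediate
5 | 6-(hydroxymethyl)-2-(3-methylbut-2-en-1-yl)-3-[(triisopropylsilyl)oxy]phenol | CC(C)=CCc1c(O[Si](C(C)C)(C(C)C)C(C)C)ccc(CO)c1O | intermediate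
6 | 2-(3-methylbut-2-en-1-yl)-6-{[(4-methylphenyl)sulfonyl]methyl}-3-[(triisopropylsilyl)oxy]phenol | CC(C)=CCc1c(O[Si](C(C)C)(C(C)C)C(C)C)ccc(CS(=O)(=O)c2ccc(C)cc2)c1O | intermediate
7 | 3-methylbut-2-enal | CC(C)=CC=O | starting material
8 | 2-hydroxy-3-(3-methylbut-2-en-1-ylidene)-4-oxocyclohexa-1,5-diene-1-carbaldehyde (1-oxatriene) | CC(C)=CC=C1C(=O)C=CC(C=O)=C1O | intermediate
9 | 5-hydroxy-2,2-dimethyl-2H-chromene-6-carbaldehyde | CC1(C)C=Cc2c(O)c(C=O)ccc2O1 | intermediate
10 | 5-[(tert-butyldimethylsilyl)oxy]-2,2-dimethyl-2H-chromene-6-carbaldehyde | CC1(C)C=Cc2c(O[Si](C)(C)C(C)(C)C)c(C=O)ccc2O1 | intermediate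
11 | tert-butyl{[6-(2-methoxyethenyl)-2,2-dimethyl-2H-chromen-5-yl]oxy}dimethylsilane (E/Z mixture) | COC=Cc1ccc2OC(C)(C)C=Cc2c1O[Si](C)(C)C(C)(C)C | intermediate
12 | {5-[(tert-butyldimethylsilyl)oxy]-2,2-dimethyl-2H-chromen-6-yl}acetaldehyde | O=CCc1ccc2OC(C)(C)C=Cc2c1O[Si](C)(C)C(C)(C)C | intermediate
13 | 6-methylidene-2-(3-methylbut-2-en-1-yl)-3-[(triisopropylsilyl)oxy]cyclohexa-2,4-dien-1-one (ortho-quinone methide) | CC(C)=CCC1=C(O[Si](C(C)C)(C(C)C)C(C)C)C=CC(=C)C1=O | intermediate
14 | E-enamine of 12 with (S)-2-[diphenyl(trimethylsilyloxy)methyl]pyrrolidine | C[Si](C)(C)OC(c1ccccc1)(c1ccccc1)[C@@H]1CCCN1/C=C/c1ccc2OC(C)(C)C=Cc2c1O[Si](C)(C)C(C)(C)C | intermediate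
15 | (3S)-3-{5-[(tert-butyldimethylsilyl)oxy]-2,2-dimethyl-2H-chromen-6-yl}-2-{(2S)-2-[diphenyl(trimethylsilyloxy)methyl]pyrrolidin-1-yl}-8-(3-methylbut-2-en-1-yl)-7-[(triisopropylsilyl)oxy]chroman (cyclic N,O-aminal, C2 unassigned) | CC(C)=CCc1c(O[Si](C(C)C)(C(C)C)C(C)C)ccc2c1OC(N1CCC[C@H]1C(c1ccccc1)(c1ccccc1)O[Si](C)(C)C)[C@H](c1ccc3c(c1O[Si](C)(C)C(C)(C)C)C=CC(C)(C)O3)C2 | intermediate
16 | (3S)-3-{5-[(tert-butyldimethylsilyl)oxy]-2,2-dimethyl-2H-chromen-6-yl}-8-(3-methylbut-2-en-1-yl)-7-[(triisopropylsilyl)oxy]chroman-2-ol (both C2 epimers) | CC(C)=CCc1c(O[Si](C(C)C)(C(C)C)C(C)C)ccc2c1OC(O)[C@H](c1ccc3c(c1O[Si](C)(C)C(C)(C)C)C=CC(C)(C)O3)C2 | intermediate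
17 | tert-butyl({6-[(3S)-8-(3-methylbut-2-en-1-yl)-7-[(triisopropylsilyl)oxy]chroman-3-yl]-2,2-dimethyl-2H-chromen-5-yl}oxy)dimethylsilane | CC(C)=CCc1c(O[Si](C(C)C)(C(C)C)C(C)C)ccc2c1OC[C@H](c1ccc3c(c1O[Si](C)(C)C(C)(C)C)C=CC(C)(C)O3)C2 | intermediate
18 | (3S)-3-(5-hydroxy-2,2-dimethyl-2H-chromen-6-yl)-8-(3-methylbut-2-en-1-yl)chroman-7-ol | CC(C)=CCc1c(O)ccc2c1OC[C@H](c1ccc3c(c1O)C=CC(C)(C)O3)C2 | target

**Step count and risks**
Total step count: 11. Longest linear sequence: 7 steps (steps 1–4 then 9–11, or steps 5–8 then 9–11).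

Steps most likely to fail:

1. Step 9. What may go wrong: erosion of the C3 configuration through enol or enamine exchange at the α-aryl aldehyde carbon, N-alkylation of the amine catalyst by the quinone methide, and self-condensation of the quinone methide before it is trapped. The fallback replaces the cycloaddition by an auxiliary-controlled enolate alkylation and closes ring C through O1–C2; it sets out from 12 and 4 and comes back to the route at 17.
   - Chlorite oxidation of 12 (NaClO2, NaH2PO4, 2-methylbut-2-ene, t-BuOH/H2O) should give {5-[(tert-butyldimethylsilyl)oxy]-2,2-dimethyl-2H-chromen-6-yl}acetic acid F1. Pivaloyl chloride/Et3N converts it into the mixed pivalic anhydride F2 (not isolated), which acylates lithiated (S)-4-benzyl-2-oxazolidinone (n-BuLi, THF, −78 °C) to the N-arylacetyl oxazolidinone F3.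
   - Separately, 4 is O-allylated under Mitsunobu conditions (allyl alcohol, PPh3, DIAD, THF) to the 2-allyloxy aldehyde F4, reduced (NaBH4) to the benzyl alcohol F5 and converted (CBr4, PPh3, CH2Cl2, 0 °C) into the benzyl bromide F6, used crude.
   - The sodium Z-enolate of F3 (NaN(SiMe3)2, THF, −78 °C) should be alkylated by F6 on the face away from the benzyl group of the auxiliary to give the (2S)-imide F7. LiBH4 (THF, 0 °C) releases the auxiliary and gives the primary alcohol F8. Pd(PPh3)4 (cat.) with morpholine removes the allyl group to give the phenol-alcohol F9, and Mitsunobu etherification (PPh3, DIAD, THF) closes ring C to 17.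

2. Step 10. What may go wrong: loss of the C3 proton from the oxocarbenium ion to a 4H-chromene followed by reprotonation (racemisation), and acid-induced ionic hydrogenation or cyclisation at the chromene and prenyl alkenes. The fallback avoids a cation at C2 and re-makes O1–C2 by displacement; it sets out from 16 and comes back at 17. NaBH4 (THF/MeOH, 0 °C) should reduce the open hydroxy-aldehyde tautomer of 16 to the phenol-alcohol F10 (the same structure as F9), and Mitsunobu etherification (PPh3, DIAD, THF, 0 °C) closes ring C to 17.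

3. Step 1. What may go wrong: poor regioselectivity, with O-prenylation, C5-prenylation and double prenylation competing. The fallback delivers the prenyl group by a sigmatropic shift; it sets out from 1 and comes back at 3. The non-chelated C4 hydroxyl of 1 is etherified with 3-chloro-3-methylbut-1-yne (K2CO3, KI, CuI cat., acetone, reflux) to the propargyl ether F11. Semi-hydrogenation (H2, Pd/CaCO3 poisoned with Pb(OAc)2, quinoline, EtOAc) gives the 1,1-dimethylallyl ether F12. Heating (N,N-diethylaniline, 130–180 °C) should bring about the aromatic Claisen rearrangement through the dienone F13 (not isolated), which tautomerises to 3; bond fixation in the chelated salicylaldehyde directs the shift to C3.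

**Further compounds**
F1 | step 9 | {5-[(tert-butyldimethylsilyl)oxy]-2,2-dimethyl-2H-chromen-6-yl}acetic acid | OC(=O)Cc1ccc2OC(C)(C)C=Cc2c1O[Si](C)(C)C(C)(C)C
F2 | step 9 | {5-[(tert-butyldimethylsilyl)oxy]-2,2-dimethyl-2H-chromen-6-yl}acetic 2,2-dimethylpropanoic anhydride | CC(C)(C)C(=O)OC(=O)Cc1ccc2OC(C)(C)C=Cc2c1O[Si](C)(C)C(C)(C)C
F3 | step 9 | (4S)-4-benzyl-3-({5-[(tert-butyldimethylsilyl)oxy]-2,2-dimethyl-2H-chromen-6-yl}acetyl)-1,3-oxazolidin-2-one | O=C(Cc1ccc2OC(C)(C)C=Cc2c1O[Si](C)(C)C(C)(C)C)N1[C@@H](Cc2ccccc2)COC1=O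
F4 | step 9 | 3-(3-methylbut-2-en-1-yl)-2-(prop-2-en-1-yloxy)-4-[(triisopropylsilyl)oxy]benzaldehyde | CC(C)=CCc1c(O[Si](C(C)C)(C(C)C)C(C)C)ccc(C=O)c1OCC=C
F5 | step 9 | {3-(3-methylbut-2-en-1-yl)-2-(prop-2-en-1-yloxy)-4-[(triisopropylsilyl)oxy]phenyl}methanol | CC(C)=CCc1c(O[Si](C(C)C)(C(C)C)C(C)C)ccc(CO)c1OCC=C
F6 | step 9 | {[4-(bromomethyl)-2-(3-methylbut-2-en-1-yl)-3-(prop-2-en-1-yloxy)phenyl]oxy}triisopropylsilane | CC(C)=CCc1c(O[Si](C(C)C)(C(C)C)C(C)C)ccc(CBr)c1OCC=C
F7 | step 9 | (4S)-4-benzyl-3-[(2S)-2-{5-[(tert-butyldimethylsilyl)oxy]-2,2-dimethyl-2H-chromen-6-yl}-3-{3-(3-methylbut-2-en-1-yl)-2-(prop-2-en-1-yloxy)-4-[(triisopropylsilyl)oxy]phenyl}propanoyl]-1,3-oxazolidin-2-one | CC(C)=CCc1c(O[Si](C(C)C)(C(C)C)C(C)C)ccc(C[C@@H](c2ccc3OC(C)(C)C=Cc3c2O[Si](C)(C)C(C)(C)C)C(=O)N2[C@@H](Cc3ccccc3)COC2=O)c1OCC=C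
F8 | step 9 | (2S)-2-{5-[(tert-butyldimethylsilyl)oxy]-2,2-dimethyl-2H-chromen-6-yl}-3-{3-(3-methylbut-2-en-1-yl)-2-(prop-2-en-1-yloxy)-4-[(triisopropylsilyl)oxy]phenyl}propan-1-ol | CC(C)=CCc1c(O[Si](C(C)C)(C(C)C)C(C)C)ccc(C[C@@H](c2ccc3OC(C)(C)C=Cc3c2O[Si](C)(C)C(C)(C)C)CO)c1OCC=C
F9 | step 9 | 6-[(2S)-2-{5-[(tert-butyldimethylsilyl)oxy]-2,2-dimethyl-2H-chromen-6-yl}-3-hydroxypropyl]-2-(3-methylbut-2-en-1-yl)-3-[(triisopropylsilyl)oxy]phenol | CC(C)=CCc1c(O[Si](C(C)C)(C(C)C)C(C)C)ccc(C[C@@H](c2ccc3OC(C)(C)C=Cc3c2O[Si](C)(C)C(C)(C)C)CO)c1O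
F10 | step 10 | 6-[(2S)-2-{5-[(tert-butyldimethylsilyl)oxy]-2,2-dimethyl-2H-chromen-6-yl}-3-hydroxypropyl]-2-(3-methylbut-2-en-1-yl)-3-[(triisopropylsilyl)oxy]phenol | CC(C)=CCc1c(O[Si](C(C)C)(C(C)C)C(C)C)ccc(C[C@@H](c2ccc3OC(C)(C)C=Cc3c2O[Si](C)(C)C(C)(C)C)CO)c1O
F11 | step 1 | 2-hydroxy-4-[(2-methylbut-3-yn-2-yl)oxy]benzaldehyde | C#CC(C)(C)Oc1ccc(C=O)c(O)c1
F12 | step 1 | 2-hydroxy-4-[(2-methylbut-3-en-2-yl)oxy]benzaldehyde | C=CC(C)(C)Oc1ccc(C=O)c(O)c1
F13 | step 1 | 2-hydroxy-3-(3-methylbut-2-en-1-yl)-4-oxocyclohexa-1,5-diene-1-carbaldehyde | CC(C)=CCC1C(=O)C=CC(C=O)=C1O
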